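The route rests on cutting the C1–C2 bond of the nonanone chain, directly beside ring A. The feature exploited is the free hydroxyl on C2' of ring A, ortho to the carbon that bears the ketone carbon C1. In 2-hydroxy-6-methoxybenzaldehyde that oxygen can anchor rhodium next to the formyl C–H. In one operation the aldehyde then adds as acyl and hydride across a monosubstituted alkene, joining both halves and delivering the ketone at its final oxidation level with the OH/OMe pattern intact. The alkene partner is an oct-7-enylbenzene whose para oxygen (ring B) is masked as a silyl ether; fluoride unmasks it at the end.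

Key step: step 2

Remark: chain atoms run from C1 (carbonyl carbon on ring A) to C9 (benzylic carbon on ring B). The target holds no stereocentre and no alkene, so no step has to control configuration. Aryl bromide 1 is assumed to be bought already silylated, as it is a catalogue compound.

Step 1
Reactants: 1 (4-bromophenoxy)(tert-butyl)dimethylsilane; 2 8-bromooct-1-ene
Product: 4 tert-butyldimethyl[4-(oct-7-en-1-yl)phenoxy]silane, via aryl Grignard reagent 3 (not isolated)
Conditions: 1 (1.3 equiv), Mg turnings, iodine crystal, THF, 45 °C; then 2 (1.0 equiv), Li2CuCl4 (5 mol %), THF/NMP, 0 °C to rt
Reagents that add atoms: magnesium, [Mg] (present in intermediate 3 only, absent from 4)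
Why: Magnesium inserts into the aryl C–Br bond without touching the silyl ether, and the derived arylcopper species displaces the unhindered primary bromide in an SN2-like Kochi-type copper-catalysed Grignard cross-coupling that leaves the remote terminal alkene alone, with 2 kept limiting so that no bromoalkene reaches step 2.

Step 2
Reactants: 4 tert-butyldimethyl[4-(oct-7-en-1-yl)phenoxy]silane; 5 2-hydroxy-6-methoxybenzaldehyde
Product: 6 9-[4-(tert-butyldimethylsilyloxy)phenyl]-1-(2-hydroxy-6-methoxyphenyl)nonan-1-one
Conditions: 5 (1.0 equiv), 4 (1.3 equiv), [Rh(cod)Cl]2 (2.5 mol %), rac-BINOL N,N-diisopropylphosphoramidite (5 mol %), K3PO4 (10 mol %), degassed 2-MeTHF, 70 °C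
Reagents that add atoms: none
Why: K3PO4 deprotonates the ring A phenol, the phenoxide displaces chloride on monovalent rhodium and the neighbouring formyl C–H adds oxidatively, giving a five-membered O,C-chelated acyl hydride of trivalent rhodium whose rigidity holds back CO extrusion. Alkene 4 then binds and inserts into Rh–H so that the metal ends on the unsubstituted carbon, reductive elimination forges C1–C2, and proton exchange with fresh 5 releases 6. The closest known reaction type is the chelation-assisted intermolecular hydroacylation of unactivated 1-alkenes with salicylaldehydes under rhodium/phosphoramidite catalysis, which should tolerate the second ortho substituent (OMe) on the aldehyde. No ring is closed and no stereocentre is created, so a racemic ligand is enough. The selectivity needed is linear over branched addition, with coupling outrunning chain-walking of the double bond; the bulky monodentate ligand favours the primary alkyl rhodium species, the alkene carries no directing group that could favour the secondary one, and the modest excess of 4 covers any isomerised material. The aryl silyl ether should hold because only a catalytic amount of poorly soluble base is present and silyl transfer to 5 would cost its intramolecular hydrogen bond.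

Step 3
Reactants: 6 9-[4-(tert-butyldimethylsilyloxy)phenyl]-1-(2-hydroxy-6-methoxyphenyl)nonan-1-one
Product: 7 1-(2-hydroxy-6-methoxyphenyl)-9-(4-hydroxyphenyl)nonan-1-one (CNP0117926.0)
Conditions: Bu4NF (1.1 equiv), AcOH (1.1 equiv), THF, 0 °C to rt
Reagents that add atoms: none
Why: This is a fluoride-mediated desilylation, driven by the strong Si–F bond and the good phenoxide leaving group, and the acetic acid buffer keeps the medium too mild to disturb the enolisable hydroxyaryl ketone or the methyl ether.

Compound list
1 | (4-bromophenoxy)(tert-butyl)dimethylsilane | CC(C)(C)[Si](C)(C)Oc1ccc(Br)cc1 | starting material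
2 | 8-bromooct-1-ene | C=CCCCCCCBr | starting material
3 | [4-(tert-butyldimethylsilyloxy)phenyl]magnesium bromide | CC(C)(C)[Si](C)(C)Oc1ccc([Mg]Br)cc1 | intermediate
4 | tert-butyldimethyl[4-(oct-7-en-1-yl)phenoxy]silane | C=CCCCCCCc1ccc(O[Si](C)(C)C(C)(C)C)cc1 | intermediate
5 | 2-hydroxy-6-methoxybenzaldehyde | COc1cccc(O)c1C=O | starting material
6 | 9-[4-(tert-butyldimethylsilyloxy)phenyl]-1-(2-hydroxy-6-methoxyphenyl)nonan-1-one | COc1cccc(O)c1C(=O)CCCCCCCCc1ccc(O[Si](C)(C)C(C)(C)C)cc1 | intermediate
7 | 1-(2-hydroxy-6-methoxyphenyl)-9-(4-hydroxyphenyl)nonan-1-one | COc1cccc(O)c1C(=O)CCCCCCCCc1ccc(O)cc1 | target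

Total step count: 3
Longest linear sequence: 3 steps (1 → 4 → 6 → 7)

Steps most likely to fail

1. Step 2.
- **Risk:** CO may be extruded from the acyl rhodium hydride before the alkene inserts. The double bond of 4 may walk into the chain faster than it couples. The addition may also drift towards the branched mode.
- **Fallback:** The C2–C3 bond is made by enolate alkylation in place of C1–C2. The fallback sets out from Grignard reagent 3, which is coupled under Li2CuCl4 catalysis (THF, 0 °C) with an excess of purchased 1,7-dibromoheptane to give [4-(7-bromoheptyl)phenoxy](tert-butyl)dimethylsilane F1. Purchased 1-(2-hydroxy-6-methoxyphenyl)ethan-1-one is doubly deprotonated with LiN(iPr)2 (2.2 equiv, THF, −78 to 0 °C) to dilithium 3-methoxy-2-(1-oxidoethenyl)phenolate F2. The enolate carbon of F2, formed last and therefore the more reactive site, should be alkylated by F1 (DMPU, −78 °C to rt). Aqueous NH4Cl work-up brings the route back at 6.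

2. Step 1.
- **Risk:** Aryl transfer from copper to the alkyl bromide may be sluggish, which would let oxidative homocoupling of the Grignard reagent and bromine–magnesium exchange consume both partners.
- **Fallback:** The polarity is reversed in a Negishi coupling. The fallback sets out from 2, into which LiCl-activated zinc dust inserts (THF, 50 °C) to give bromo(oct-7-en-1-yl)zinc F3. This reagent is coupled with aryl bromide 1 under PdCl2(dppf) (3 mol %) in THF at 60 °C. The sequence is oxidative addition of the aryl bromide to zerovalent palladium, transmetalation and reductive elimination. The medium is free of base, so the silyl ether should survive, and the wide-bite-angle ligand should suppress β-hydride elimination. The route is rejoined at 4.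

3. Step 3.
- **Risk:** Base may trigger condensation at the enolisable C2 position, or the polar bisphenol may be lost while the ammonium salts are washed out.
- **Fallback:** The order of events is changed. The fallback sets out from 4, which carries no ketone. The same buffered fluoride (Bu4NF, AcOH, THF) gives 4-(oct-7-en-1-yl)phenol F4, and the hydroacylation with 5 under the conditions of step 2 is then run on this free phenol. The ring B hydroxyl is less acidic than that of 5 and cannot chelate, so the catalytic base and the metal should stay on 5. The route is rejoined directly at 7.

Further compounds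
F1 | step 2 | [4-(7-bromoheptyl)phenoxy](tert-butyl)dimethylsilane | BrCCCCCCCc1ccc(O[Si](C)(C)C(C)(C)C)cc1
F2 | step 2 | dilithium 3-methoxy-2-(1-oxidoethenyl)phenolate | [Li+].[Li+].COc1cccc([O-])c1C([O-])=C
F3 | step 1 | bromo(oct-7-en-1-yl)zinc | C=CCCCCCC[Zn]Br
F4 | step 3 | 4-(oct-7-en-1-yl)phenol | C=CCCCCCCc1ccc(O)cc1
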